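Remark on the chemistry: diol 7 is carried as an unassigned mixture of carbinol epimers, because step 5 erases those two centres. Zn(BH4)2 is taken as a pre-made ethereal solution, and compounds 1, 3, 10 and 13 are taken as catalogue materials. Steps 3, 7 and 9 are twofold reactions on a bifunctional partner. In each, the second equivalent of the monofunctional partner is entered on the line of reagents that add atoms, so that every atom of the product is accounted for.

## The problem

Compound 16 has five unfused rings: a tetrahydrofuran with methyl groups at C3 and C4 and a 4-oxy-3-methoxyphenyl (guaiacyl) ring at each of C2 and C5, and on each phenolic oxygen a 1-(3,4-dimethoxyphenyl)-1-hydroxypropan-2-yl arm ending in a veratryl ring. Of the eight stereocentres, the four on the tetrahydrofuran (2S,3S,4R,5R) form a meso pattern: the aryl groups are cis to each other, the methyl groups are cis to each other, and each aryl group is trans to its neighbouring methyl group. Only relative configuration is needed there, and C3/C4 can dictate C2/C5. The four arm centres (1R,2S in each arm, the erythro series) lie beyond a para-disubstituted benzene ring and cannot be controlled by the core, so their absolute configuration must come from a chiral building block, after which the ether-bearing carbon of each arm can direct its neighbouring carbinol. Because the two arms are identical and homochiral, every operation on the meso core can be run twofold and no desymmetrization is needed. The fragile sites are the four electron-rich benzylic C–O bonds (two ring ether bonds and two secondary carbinols), which ionize in acid and can be hydrogenolysed, and the α-aryloxy carbonyl intermediates of any arm synthesis, which epimerize with base. The same lability makes the key step possible: C2 and C5 are benzylic ether carbons on aryl rings with a para oxygen, so each C2–O1 or C5–O1 bond can open reversibly to a stabilized cation and reclose, whereas C3 and C4 have no such pathway. The most stable arrangement of the core is the one required.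

## Retrosynthesis

The two carbinol C–H bonds of 16 are cut first, giving diketone 15. The carbinols are the most acid-sensitive positions and are best made last, without protection. Attaching a finished hydroxy arm would instead require a protecting group on each carbinol. In 15 the neighbouring (S)-configured ether carbon can steer a chelating hydride, so two stereocentres are removed from the problem. The forward reaction must be erythro-selective at two independent sites and must not be basic.

The two carbonyl–veratryl bonds of 15 are cut next, giving bis(N-methoxy-N-methylamide) 12 and two equivalents of aryl Grignard reagent 14, made from bromide 13. Ready-made α-aryloxy aryl ketones and their α-leaving-group precursors racemize easily. Each amide group takes exactly one aryl group and releases the ketone only on a mild quench. Amide 12 is the aminolysis product of diester 11.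

The two ether bonds between the phenolic oxygens and the arm carbons of 11 are then cut, leading to bisphenol 9 and two equivalents of methyl (R)-lactate 10. The phenols are the natural nucleophiles, and displacement at the lactate carbon with inversion gives the (S) configuration. Compound 10 is then the only source of absolute configuration in the route. Both phenols of the meso core are alkylated, so no selectivity between them is required. The precursor loses both arms and becomes achiral.

Bisphenol 9 comes from dibenzyl ether 8. Benzyl withstands the organolithium, hydride and Lewis acid of the earlier steps and is removed under neutral conditions.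

The key cut is the C2–O1 bond of 8, which opens the ring to diol 7. Cutting the C–aryl bonds, or building the ring by an annulation, would demand kinetic control at C2 and C5. The C–O cut lets these centres settle by equilibration, so the carbinol configurations of 7 are irrelevant. One ring and two controlled stereocentres are removed. The forward reaction must favour capture by oxygen over capture by the second arene, and must run long enough to equilibrate.

Diol 7 is the reduction product of meso diketone 6. The two carbonyl–aryl bonds of 6 are cut to give meso bis(N-methoxy-N-methylamide) 4 and two equivalents of aryllithium 5. Compound 5 comes from bromide 2, the benzyl ether of phenol 1, and 4 comes from meso acid 3. Oxidative dimerization of a propiophenone enolate would give meso and racemic diketones together. Acylation of an aryl nucleophile by a derivative of 3 brings the cis-dimethyl relation in intact. The forward steps must not enolize the two α-carbons.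

## Roads not taken

Alternative 1: This road cuts the two aryl–oxygen bonds between the guaiacyl rings and the arms. A meso dibromide core A2 would be coupled twice with the carbinol-protected arm alcohol A3 under [Pd(C3H5)Cl]2, t-BuBrettPhos and Cs2CO3 to give the doubly protected target A1. No bond to a stereocentre is broken, so the configuration of A3 is retained.
- Merits: it is the most convergent of the four plans. Both arm stereocentres are made and checked once, on a small fragment. It needs no inversion step, no late reduction and no base-sensitive α-aryloxy carbonyl compound. In these respects it is better than the chosen plan.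
- Weak points: palladium alkoxides of secondary alcohols with β-hydrogens tend to undergo β-hydride elimination. The aryl bromide is electron-rich and ortho-substituted, the alcohol is branched next to a bulky protected benzylic carbon, and two such couplings must succeed on one molecule. A2 has bromine where the para oxygen should be, so its C2 and C5 cannot be equilibrated by ionization and the core would need separate kinetic control. The final deprotection of A1 must spare four acid-labile benzylic C–O bonds.
- Comparison: the chosen plan is more linear after the core. Against that it sets well-precedented reactions throughout and a core whose configuration is set by thermodynamics.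

Alternative 2: This road cuts the C2–aryl and C5–aryl bonds. An all-cis tetrahydrofuran diacid A5 would lose two CO2 under Ir[dF(CF3)ppy]2(dtbbpy)PF6 and NiCl2(dimethoxyethane) photocatalysis, and each α-oxy radical would be joined to the arm-bearing aryl bromide A6, giving the silyl-protected target A4.
- Merits: convergence is maximal, and the longest linear sequence could be shorter than in the chosen plan. α-Oxy acids are the best substrate class for this coupling. Capture of each radical on the face away from the neighbouring methyl group would give the required trans relations directly.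
- Weak points: two couplings must occur on one small ring, with protodecarboxylation competing at each. The selectivity at C2 and C5 is kinetic and cannot be corrected afterwards without endangering the arms. A6 is electron-rich and slow to add oxidatively to nickel. A5 needs its own synthesis. Every failed attempt consumes two equivalents of A6, the most valuable fragment.
- Comparison: the chosen plan places its one uncertain step early, on inexpensive achiral material, and lets equilibration set C2 and C5.

Alternative 3: This road cuts the C5–O1 and C2–C3 bonds. Sn(OTf)2 would open the cis donor–acceptor cyclopropane A8. The oxygen of aldehyde A9 would attack the benzylic carbon with inversion, and the malonate carbon would close onto the oxocarbenium carbon, giving the 2,5-cis tetrahydrofuran diester A7.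
- Merits: the ring and two bonds form in one step, with dependable 2,5-cis selectivity and an ideal electron-rich donor. That A7 is racemic does not matter, because the final core is meso. As a ring-forming reaction it is as well precedented as the chosen cyclization, and its cis selectivity is kinetic and needs no equilibration time.
- Weak points: C3 arrives as a quaternary diester carbon. It must become a CH–CH3 group with the methyl cis to the C4 methyl, which takes a dealkoxycarbonylation, an ester-to-methyl reduction sequence and control of the C3 configuration. That is several extra steps on a ring with two labile benzylic ether bonds. A8 also requires a cis-selective cyclopropane synthesis.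
- Comparison: the chosen plan brings both methyl groups and their cis relation from 3 and reaches the core in fewer steps.

Key step: step 5

## Route

Step 1
Reactants: 1 4-bromo-2-methoxyphenol
Product: 2 1-(benzyloxy)-4-bromo-2-methoxybenzene
Conditions: BnBr, K2CO3, DMF, rt
Reagents that add atoms: benzyl bromide, BrCc1ccccc1
Why: Williamson etherification of a phenoxide with a primary benzylic bromide; the benzyl ether survives the organolithium, hydride and Lewis acid steps and is later removed under neutral conditions.

Step 2
Reactants: 3 meso-2,3-dimethylsuccinic acid
Product: 4 (2R,3S)-N1,N4-dimethoxy-N1,N4,2,3-tetramethylbutanediamide (meso)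
Conditions: MeNHOMe·HCl, EDC·HCl, HOBt, N-methylmorpholine, CH2Cl2, 0 °C to rt
Reagents that add atoms: N,O-dimethylhydroxylamine hydrochloride, CNOC.Cl
Why: Carbodiimide amide coupling of both carboxyl groups through the hydroxybenzotriazole active ester; the α-carbons carry no acylamino group and are not enolized by the weak amine base, so the meso relation of 3 should be kept.

Step 3
Reactants: 2 1-(benzyloxy)-4-bromo-2-methoxybenzene (two equivalents), 4 (2R,3S)-N1,N4-dimethoxy-N1,N4,2,3-tetramethylbutanediamide
Product: 6 (2R,3S)-1,4-bis[4-(benzyloxy)-3-methoxyphenyl]-2,3-dimethylbutane-1,4-dione (meso), via [4-(benzyloxy)-3-methoxyphenyl]lithium 5 (not isolated)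
Conditions: 2 (2.2 equiv), n-BuLi (2.2 equiv), THF, −78 °C; then 4 (1 equiv), −78 to 0 °C; aq NH4Cl
Reagents that add atoms: 1-(benzyloxy)-4-bromo-2-methoxybenzene 2 (second equivalent), COc1cc(Br)ccc1OCc1ccccc1
Why: Bromine–lithium exchange followed by a twofold Weinreb ketone synthesis, in which two molecules of aryllithium 5 acylate the two amide groups of 4; the chelated tetrahedral adducts persist until the quench, so each amide accepts one aryl group and no enolizable ketone meets the organolithium.

Step 4
Reactants: 6 (2R,3S)-1,4-bis[4-(benzyloxy)-3-methoxyphenyl]-2,3-dimethylbutane-1,4-dione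
Product: 7 (2R,3S)-1,4-bis[4-(benzyloxy)-3-methoxyphenyl]-2,3-dimethylbutane-1,4-diol (C1 and C4 each a mixture of both configurations)
Conditions: LiAlH4, THF, −78 to 0 °C; H2O, aq NaOH
Reagents that add atoms: none
Why: Hydride reduction of both aryl ketones in an aprotic solvent at low temperature should outpace enolization, so the C2/C3 relation is kept; the carbinol configurations need no control because step 5 erases them.

Step 5
Reactants: 7 (2R,3S)-1,4-bis[4-(benzyloxy)-3-methoxyphenyl]-2,3-dimethylbutane-1,4-diol (C1 and C4 each a mixture of both configurations)
Product: 8 (2R,3R,4S,5S)-2,5-bis[4-(benzyloxy)-3-methoxyphenyl]-3,4-dimethyltetrahydrofuran (meso; 2,3-trans, 3,4-cis, 4,5-trans)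
Conditions: BF3·OEt2 (0.2 equiv), CH2Cl2, −30 to 0 °C; Et3N quench
Reagents that add atoms: none
Why: BF3 complexes either benzylic hydroxyl, and its departure leaves a benzylic cation that the para benzyloxy oxygen stabilizes as a quinone-methide-like oxocarbenium ion; the second hydroxyl adds to it and forms the C2–O1 bond. The closest known reaction type is the acid-catalysed cyclodehydration of 1,4-diaryl-2,3-dimethylbutane-1,4-diols to 2,5-diaryl-3,4-dimethyltetrahydrofurans. The tetrahydrofuran closes in the 5-exo-trig mode: the attacked cationic carbon becomes a ring atom and its π partner, the aryl ipso carbon, stays outside the ring. C2 and C5 are set under thermodynamic control by the fixed methyl-bearing centres C3 and C4, because both ring C–O bonds re-ionize under the reaction conditions until each aryl group sits trans to its neighbouring methyl group, whichever carbinol epimers of 7 entered. C3 and C4 carry no leaving group and keep the cis relation brought in from 3. The step needs oxygen capture to win over Friedel–Crafts attack by the second arene and over proton loss to a styrene; the five-membered closure is fast and reversible, and low temperature, a substoichiometric Lewis acid and an amine quench hold the irreversible pathways back.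

Step 6
Reactants: 8 (2R,3R,4S,5S)-2,5-bis[4-(benzyloxy)-3-methoxyphenyl]-3,4-dimethyltetrahydrofuran
Product: 9 4,4'-[(2R,3R,4S,5S)-3,4-dimethyltetrahydrofuran-2,5-diyl]bis(2-methoxyphenol) (meso)
Conditions: H2 (1 atm), 10% Pd/C, EtOAc, rt
Reagents that add atoms: none
Why: Hydrogenolysis of aryl benzyl ethers; these are cleaved much faster than the secondary benzylic dialkyl ether bonds of the ring in a neutral aprotic solvent, so the reaction is stopped once two equivalents of hydrogen are taken up.

Step 7
Reactants: 9 4,4'-[(2R,3R,4S,5S)-3,4-dimethyltetrahydrofuran-2,5-diyl]bis(2-methoxyphenol), 10 methyl (R)-lactate (two equivalents)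
Product: 11 dimethyl (2S,2'S)-2,2'-{[(2R,3R,4S,5S)-3,4-dimethyltetrahydrofuran-2,5-diyl]bis[(2-methoxy-4,1-phenylene)oxy]}dipropanoate
Conditions: 10 (2.4 equiv), PPh3, DIAD, THF, 0 °C to rt
Reagents that add atoms: methyl (R)-lactate 10 (second equivalent), C[C@@H](O)C(=O)OC
Why: Twofold Mitsunobu etherification, one molecule of 10 for each phenol of 9; each phenol displaces the activated lactate hydroxyl by SN2 with inversion, so the (R) centre of 10 becomes the (S) aryloxy carbon of each arm, and the neutral conditions spare the ring.

Step 8
Reactants: 11 dimethyl (2S,2'S)-2,2'-{[(2R,3R,4S,5S)-3,4-dimethyltetrahydrofuran-2,5-diyl]bis[(2-methoxy-4,1-phenylene)oxy]}dipropanoate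
Product: 12 (2S,2'S)-2,2'-{[(2R,3R,4S,5S)-3,4-dimethyltetrahydrofuran-2,5-diyl]bis[(2-methoxy-4,1-phenylene)oxy]}bis(N-methoxy-N-methylpropanamide)
Conditions: MeNHOMe·HCl, i-PrMgCl, THF, −20 to 0 °C
Reagents that add atoms: N,O-dimethylhydroxylamine hydrochloride, CNOC.Cl
Why: Direct aminolysis of both esters by the chloromagnesium amide of N,O-dimethylhydroxylamine; the weakly basic magnesium amide and the low temperature should leave the α-aryloxy stereocentres untouched.

Step 9
Reactants: 12 (2S,2'S)-2,2'-{[(2R,3R,4S,5S)-3,4-dimethyltetrahydrofuran-2,5-diyl]bis[(2-methoxy-4,1-phenylene)oxy]}bis(N-methoxy-N-methylpropanamide), 13 4-bromo-1,2-dimethoxybenzene (two equivalents)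
Product: 15 (2S,2'S)-2,2'-{[(2R,3R,4S,5S)-3,4-dimethyltetrahydrofuran-2,5-diyl]bis[(2-methoxy-4,1-phenylene)oxy]}bis[1-(3,4-dimethoxyphenyl)propan-1-one], via (3,4-dimethoxyphenyl)magnesium bromide 14 (not isolated)
Conditions: 13 (2.5 equiv), Mg, THF, rt; then 12 (1 equiv), THF, −10 to 0 °C; aq NH4Cl
Reagents that add atoms: 4-bromo-1,2-dimethoxybenzene 13 (second equivalent), COc1ccc(Br)cc1OC
Why: Twofold Weinreb ketone synthesis in which two molecules of aryl Grignard reagent 14 acylate the two amide groups of 12; each magnesium chelate stops at the ketone oxidation level and the mildly acidic quench frees the α-aryloxy ketones without exposing them to base.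

Step 10
Reactants: 15 (2S,2'S)-2,2'-{[(2R,3R,4S,5S)-3,4-dimethyltetrahydrofuran-2,5-diyl]bis[(2-methoxy-4,1-phenylene)oxy]}bis[1-(3,4-dimethoxyphenyl)propan-1-one]
Product: 16 (1R,2S)-1-(3,4-dimethoxyphenyl)-2-{4-[(2S,3S,4R,5R)-5-(4-{[(1R,2S)-1-(3,4-dimethoxyphenyl)-1-hydroxypropan-2-yl]oxy}-3-methoxyphenyl)-3,4-dimethyltetrahydrofuran-2-yl]-2-methoxyphenoxy}propan-1-ol
Conditions: Zn(BH4)2, Et2O/CH2Cl2, −40 to 0 °C; aq NH4Cl
Reagents that add atoms: none
Why: Chelation-controlled (Cram chelate) reduction; zinc bridges the carbonyl oxygen and the α-aryloxy oxygen, hydride enters past the small α-hydrogen, and each (S) ether carbon thereby sets its neighbouring carbinol as (R), the erythro arm.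

## Compound list

1 | 4-bromo-2-methoxyphenol | COc1cc(Br)ccc1O | starting material
2 | 1-(benzyloxy)-4-bromo-2-methoxybenzene | COc1cc(Br)ccc1OCc1ccccc1 | intermediate
3 | meso-2,3-dimethylsuccinic acid, (2R,3S)-2,3-dimethylbutanedioic acid | OC(=O)[C@H](C)[C@H](C)C(O)=O | starting material
4 | (2R,3S)-N1,N4-dimethoxy-N1,N4,2,3-tetramethylbutanediamide (meso) | CON(C)C(=O)[C@H](C)[C@H](C)C(=O)N(C)OC | intermediate
5 | [4-(benzyloxy)-3-methoxyphenyl]lithium | COc1cc([Li])ccc1OCc1ccccc1 | intermediate (not isolated)
6 | (2R,3S)-1,4-bis[4-(benzyloxy)-3-methoxyphenyl]-2,3-dimethylbutane-1,4-dione (meso) | COc1cc(ccc1OCc1ccccc1)C(=O)[C@H](C)[C@H](C)C(=O)c1ccc(OCc2ccccc2)c(OC)c1 | intermediate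
7 | (2R,3S)-1,4-bis[4-(benzyloxy)-3-methoxyphenyl]-2,3-dimethylbutane-1,4-diol, C1/C4 epimer mixture | COc1cc(ccc1OCc1ccccc1)C(O)[C@H](C)[C@H](C)C(O)c1ccc(OCc2ccccc2)c(OC)c1 | intermediate
8 | (2R,3R,4S,5S)-2,5-bis[4-(benzyloxy)-3-methoxyphenyl]-3,4-dimethyltetrahydrofuran (meso) | COc1cc(ccc1OCc1ccccc1)[C@H]1O[C@@H](c2ccc(OCc3ccccc3)c(OC)c2)[C@H](C)[C@@H]1C | intermediate
9 | 4,4'-[(2R,3R,4S,5S)-3,4-dimethyltetrahydrofuran-2,5-diyl]bis(2-methoxyphenol) (meso) | COc1cc(ccc1O)[C@H]1O[C@@H](c2ccc(O)c(OC)c2)[C@H](C)[C@@H]1C | intermediate
10 | methyl (R)-lactate, methyl (2R)-2-hydroxypropanoate | C[C@@H](O)C(=O)OC | starting material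
11 | dimethyl (2S,2'S)-2,2'-{[(2R,3R,4S,5S)-3,4-dimethyltetrahydrofuran-2,5-diyl]bis[(2-methoxy-4,1-phenylene)oxy]}dipropanoate | COC(=O)[C@H](C)Oc1ccc(cc1OC)[C@H]1O[C@@H](c2ccc(O[C@@H](C)C(=O)OC)c(OC)c2)[C@H](C)[C@@H]1C | intermediate
12 | (2S,2'S)-2,2'-{[(2R,3R,4S,5S)-3,4-dimethyltetrahydrofuran-2,5-diyl]bis[(2-methoxy-4,1-phenylene)oxy]}bis(N-methoxy-N-methylpropanamide) | CON(C)C(=O)[C@H](C)Oc1ccc(cc1OC)[C@H]1O[C@@H](c2ccc(O[C@@H](C)C(=O)N(C)OC)c(OC)c2)[C@H](C)[C@@H]1C | intermediate
13 | 4-bromo-1,2-dimethoxybenzene | COc1ccc(Br)cc1OC | starting material
14 | (3,4-dimethoxyphenyl)magnesium bromide | COc1ccc([Mg]Br)cc1OC | intermediate (not isolated)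
15 | (2S,2'S)-2,2'-{[(2R,3R,4S,5S)-3,4-dimethyltetrahydrofuran-2,5-diyl]bis[(2-methoxy-4,1-phenylene)oxy]}bis[1-(3,4-dimethoxyphenyl)propan-1-one] | COc1ccc(cc1OC)C(=O)[C@H](C)Oc1ccc(cc1OC)[C@H]1O[C@@H](c2ccc(O[C@@H](C)C(=O)c3ccc(OC)c(OC)c3)c(OC)c2)[C@H](C)[C@@H]1C | intermediate
16 | (1R,2S)-1-(3,4-dimethoxyphenyl)-2-{4-[(2S,3S,4R,5R)-5-(4-{[(1R,2S)-1-(3,4-dimethoxyphenyl)-1-hydroxypropan-2-yl]oxy}-3-methoxyphenyl)-3,4-dimethyltetrahydrofuran-2-yl]-2-methoxyphenoxy}propan-1-ol | COc1ccc([C@@H](O)[C@H](C)Oc2ccc([C@H]3O[C@@H](c4ccc(O[C@@H](C)[C@H](O)c5ccc(OC)c(OC)c5)c(OC)c4)[C@H](C)[C@@H]3C)cc2OC)cc1OC | target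

## Step count and risks

Total: 10 steps. Longest linear sequence: 9 steps (steps 2 to 10 from 3; the branch from 1 through steps 1 and 3 to 10 is equally long).

Step 5 (key step). The benzylic cation has two irreversible exits besides ring closure: Friedel–Crafts attack on the second electron-rich arene, and proton loss from C3 followed by re-protonation, which would scramble the cis-dimethyl relation. Too strong an acid or too long an exposure favours these, while too short an exposure leaves the equilibration at C2 and C5 incomplete.
- Fallback: the order of deprotection and ring closure is changed. Starting from 7, the benzyl ethers are hydrogenolysed first (H2, 10% Pd/C, EtOAc) to give 4,4'-[(2R,3S)-1,4-dihydroxy-2,3-dimethylbutane-1,4-diyl]bis(2-methoxyphenol) F1. A catalytic Brønsted acid (p-toluenesulfonic acid, CH2Cl2, 0 °C to rt) then closes and equilibrates the ring through the neutral para-quinone methide. This is a much weaker electrophile toward arenes than the O-benzyl cation, but it still adds the hydroxyl reversibly.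
- The fallback sets out from 7 and comes back at 9. It also removes the hydrogenolysis from the stage that contains the ring.

Step 3. Proton abstraction at the branched α-carbons of 4 may compete with acyl transfer. That would lower conversion and, through re-protonation on quench, erode the meso relation. The second addition next to a first tetrahedral adduct may also be slow.
- Fallback: the C2–C3 bond is formed instead of the carbonyl–aryl bonds. Aryllithium 5, made from 2 as in the route, is acylated with N-methoxy-N-methylpropanamide to give 1-[4-(benzyloxy)-3-methoxyphenyl]propan-1-one F2. Two molecules of its lithium enolate (LDA, THF, −78 °C) are joined oxidatively with CuCl2. The diketone should form as meso isomer 6 together with the racemic diastereomer (2R,3R)-rel-1,4-bis[4-(benzyloxy)-3-methoxyphenyl]-2,3-dimethylbutane-1,4-dione F3. Compound 6 is separated by crystallization, and F3 can be re-equilibrated with base and recycled.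
- The fallback sets out from 2 and comes back at 6.

Step 8. Deprotonation of the α-aryloxy ester by the magnesium amide would epimerize the arm stereocentre before aminolysis is complete, and two such centres are exposed at once.
- Fallback: the amide is installed before the ether bond. Compound 10 is converted with MeNHOMe·HCl and i-PrMgCl into (R)-2-hydroxy-N-methoxy-N-methylpropanamide F4. Two equivalents of F4 are then coupled with 9 under the Mitsunobu conditions of step 7, with inversion, so that no α-aryloxy ester ever meets a base.
- The fallback sets out from 9 and 10 and comes back at 12.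

Step 10. An aryl ether oxygen is a weaker donor than an alkyl ether oxygen. The zinc chelate may be incomplete and facial selectivity poor, and any loss is multiplied over two carbonyl groups.
- Fallback: stereocontrol is moved from the substrate to the reagent. Diketone 15 is reduced under Corey–Bakshi–Shibata conditions (BH3·SMe2 with the (R)-configured B-methyl oxazaborolidine). This is the enantiomer expected to deliver hydride to the face that gives the 1R carbinol when the veratryl ring acts as the larger ketone substituent.
- The fallback sets out from 15 and ends at 16, and it adds no compound outside the list (entry F0).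

## Further compounds

F1 | step 5 | 4,4'-[(2R,3S)-1,4-dihydroxy-2,3-dimethylbutane-1,4-diyl]bis(2-methoxyphenol), C1/C4 epimer mixture | COc1cc(ccc1O)C(O)[C@H](C)[C@H](C)C(O)c1ccc(O)c(OC)c1
F2 | step 3 | 1-[4-(benzyloxy)-3-methoxyphenyl]propan-1-one | CCC(=O)c1ccc(OCc2ccccc2)c(OC)c1
F3 | step 3 | (2R,3R)-rel-1,4-bis[4-(benzyloxy)-3-methoxyphenyl]-2,3-dimethylbutane-1,4-dione (racemic diastereomer) | COc1cc(ccc1OCc1ccccc1)C(=O)[C@H](C)[C@@H](C)C(=O)c1ccc(OCc2ccccc2)c(OC)c1
F4 | step 8 | (R)-2-hydroxy-N-methoxy-N-methylpropanamide | C[C@@H](O)C(=O)N(C)OC
F0 | step 10 | none | none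
A1 | alternative 1 | bis[2-(trimethylsilyl)ethoxymethyl] ether of 16 | COc1ccc([C@@H](OCOCC[Si](C)(C)C)[C@H](C)Oc2ccc([C@H]3O[C@@H](c4ccc(O[C@@H](C)[C@H](OCOCC[Si](C)(C)C)c5ccc(OC)c(OC)c5)c(OC)c4)[C@H](C)[C@@H]3C)cc2OC)cc1OC
A2 | alternative 1 | (2R,3R,4S,5S)-2,5-bis(4-bromo-3-methoxyphenyl)-3,4-dimethyltetrahydrofuran (meso) | COc1cc(ccc1Br)[C@H]1O[C@@H](c2ccc(Br)c(OC)c2)[C@H](C)[C@@H]1C
A3 | alternative 1 | (1R,2S)-1-(3,4-dimethoxyphenyl)-1-{[2-(trimethylsilyl)ethoxy]methoxy}propan-2-ol | COc1ccc([C@@H](OCOCC[Si](C)(C)C)[C@H](C)O)cc1OC
A4 | alternative 2 | bis(tert-butyldimethylsilyl) ether of 16 | COc1ccc([C@@H](O[Si](C)(C)C(C)(C)C)[C@H](C)Oc2ccc([C@H]3O[C@@H](c4ccc(O[C@@H](C)[C@H](O[Si](C)(C)C(C)(C)C)c5ccc(OC)c(OC)c5)c(OC)c4)[C@H](C)[C@@H]3C)cc2OC)cc1OC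
A5 | alternative 2 | (2R,3S,4R,5S)-3,4-dimethyltetrahydrofuran-2,5-dicarboxylic acid (all-cis, meso) | OC(=O)[C@H]1O[C@@H](C(O)=O)[C@@H](C)[C@H]1C
A6 | alternative 2 | 4-bromo-1-{[(1R,2S)-1-{[tert-butyl(dimethyl)silyl]oxy}-1-(3,4-dimethoxyphenyl)propan-2-yl]oxy}-2-methoxybenzene | COc1ccc([C@@H](O[Si](C)(C)C(C)(C)C)[C@H](C)Oc2ccc(Br)cc2OC)cc1OC
A7 | alternative 3 | dimethyl 2,5-cis-2,5-bis[4-(benzyloxy)-3-methoxyphenyl]-4-methyltetrahydrofuran-3,3-dicarboxylate, 4-methyl trans to the 5-aryl group (racemate) | COc1cc(ccc1OCc1ccccc1)[C@H]1O[C@@H](c2ccc(OCc3ccccc3)c(OC)c2)[C@H](C)C1(C(=O)OC)C(=O)OC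
A8 | alternative 3 | dimethyl cis-2-[4-(benzyloxy)-3-methoxyphenyl]-3-methylcyclopropane-1,1-dicarboxylate (racemate) | COC(=O)C1(C(=O)OC)[C@H](C)[C@@H]1c1ccc(OCc2ccccc2)c(OC)c1
A9 | alternative 3 | 4-(benzyloxy)-3-methoxybenzaldehyde | COc1cc(C=O)ccc1OCc1ccccc1
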